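**Retrosynthesis** (ring order: cyclopentane → cyclohexane → ring alkenes)
1. Acid ⇐ methyl ester. The (E,E)-dienyl chain ⇐ C10 aldehyde (Wittig, then HWE) ⇐ C3-vinyl. Both ring alkenes (C1=C2, C6=C7) ⇐ ketones via enol triflate and Pd/Me coupling.
2. The vicinal quaternary centres C4 then C3 are built on a rigid trans-hydrindane. C3: axial vinyl conjugate addition to a β-methyl enone (C1=O from allylic oxidation). C4: axial methylation of a β-keto ester.
3. The cyclohexane ring (C3–C4 bond) ⇐ SmI2 Reformatsky of an α-bromo ester onto an aldehyde, on a trans-2,3-disubstituted cyclopentane that is the first ring and fixes C5, C8 and C9.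
4. That cyclopentane ⇐ conjugate addition and trans enolate allylation of (R)-4-methylcyclopentenone ⇐ (R)-4-acetoxy enone ⇐ enzymatic desymmetrisation of meso 3,5-diacetoxycyclopentene.

**Locants used in all names:** six-ring C1(Me)=C2–C3(Me)(C10)–C4(Me)(CO2R)–C5–C9; five-ring C5–C6(Me)=C7–C8(Me)–C9; side chain C10=C11(Me)–C12=C13–Ph.
**Assumption:** the SMILES corresponds to a trans-fused hydrindene (H5 and H9 anti). Compounds 1, 5, 7, 20, 24 and 26 are purchased. C6-carbinol epimers in 9–14 are carried as mixtures because C6 is re-oxidised in step 24.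

---

**Step 1**
Reactants: 1 cis-3,5-diacetoxycyclopent-1-ene (meso)
Product: 2 (1R,4S)-4-hydroxycyclopent-2-en-1-yl acetate
Conditions: electric-eel acetylcholinesterase (hydrolase, EC 3.1.1.7), 0.1 M phosphate pH 7.0, 25 °C, pH-stat with 1 M NaOH, stop at 1 equiv
Reagents that add atoms: none
Why: Enzyme-catalysed asymmetric desymmetrisation (ester hydrolysis) removes only one of the two enantiotopic acetates, setting the first stereocentre.

**Step 2**
Reactants: 2
Product: 3 (R)-4-acetoxycyclopent-2-en-1-one
Conditions: Dess–Martin periodinane, NaHCO3, CH2Cl2, 0 °C, 30 min (used at once)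
Reagents that add atoms: none
Why: Oxidation of the allylic alcohol leaves the acetoxy-bearing stereocentre untouched; the γ-acyloxy enone racemises easily, so it is used cold and immediately.

**Step 3**
Reactants: 3
Product: 4 (R)-4-methylcyclopent-2-en-1-one
Conditions: Me2CuLi (1.05 equiv, CuI + 2 MeLi), Et2O, –78 °C; then DBU, CH2Cl2, –20 °C, 15 min; crude used immediately
Reagents that add atoms: lithium dimethylcuprate, C[Cu-]C.[Li+] (the Me is kept)
Why: Cuprate conjugate addition anti to OAc creates the C8-methyl stereocentre. DBU then drives E1cB loss of the β′-acetate, so the OAc stereocentre is traded for the (R)-methyl stereocentre (1,2-chirality transfer).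

**Step 4**
Reactants: 4; 5 2-(1,3-dioxolan-2-yl)ethylmagnesium bromide
Product: 6 {[(3S,4R)-3-[2-(1,3-dioxolan-2-yl)ethyl]-4-methylcyclopent-1-en-1-yl]oxy}trimethylsilane
Conditions: CuBr·SMe2 (1.2 equiv), 5 (2.4 equiv), TMSCl, HMPA, THF, –78 → –40 °C
Reagents that add atoms: trimethylsilyl chloride, C[Si](C)(C)Cl
Why: Cu-mediated 1,4-addition of the Grignard reagent occurs at C9 anti to the C8 methyl (trans), setting C9, and TMSCl traps the regiodefined enolate as the silyl enol ether.

**Step 5**
Reactants: 6; 7 allyl bromide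
Product: 8 (2R,3S,4R)-2-allyl-3-[2-(1,3-dioxolan-2-yl)ethyl]-4-methylcyclopentan-1-one
Conditions: MeLi (1.1 equiv), THF, 0 °C; then HMPA, 7, –78 → 0 °C
Reagents that add atoms: none (MeLi only removes the silyl group; allyl bromide is reactant 7)
Why: Enolate alkylation (regiospecific Li enolate from Si–O cleavage) proceeds trans to the adjacent C9 chain, setting C5, so the C4 and C1 substituents are trans (precursor of the trans ring fusion).

**Step 6**
Reactants: 8
Product: 9 C6-alcohol of 8 (cyclopentan-1-ol, 2R,3S,4R core, C6 epimer mixture)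
Conditions: NaBH4, MeOH, 0 °C, 30 min
Reagents that add atoms: none
Why: Hydride reduction masks the C6 ketone, which would otherwise enolise in steps 9–13 and could epimerise C5; the C6 configuration is irrelevant because it is re-oxidised in step 24.

**Step 7**
Reactants: 9
Product: 10 TBS ether of 9
Conditions: TBSCl, imidazole, DMF, rt, 12 h
Reagents that add atoms: tert-butyldimethylsilyl chloride, CC(C)(C)[Si](C)(C)Cl
Why: A secondary TBS ether survives the later LiHMDS, SmI2, DMP, Cr(VI) and Pd/Zn conditions and is removed selectively in step 23.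

**Step 8**
Reactants: 10
Product: 11 methyl [cyclopentyl]acetate (C5–CH2CO2Me; C6-OTBS; core configuration as in 8)
Conditions: O3, CH2Cl2/MeOH 3:1, NaHCO3, –78 °C; then Ac2O, Et3N, 0 °C → rt
Reagents that add atoms: ozone, O=[O+][O-]; methanol, CO
Why: Ozonolysis in methanol gives the α-methoxy hydroperoxide, which Ac2O/Et3N dehydrates to the methyl ester. This converts the allyl group into the C4–C(=O) unit; the acetal and TBS ether survive.

**Step 9**
Reactants: 11
Product: 12 α-bromo ester (C4–Br, C4 epimer mixture)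
Conditions: LiHMDS, TMSCl, THF, –78 °C; then NBS, –78 → 0 °C
Reagents that add atoms: N-bromosuccinimide, O=C1CCC(=O)N1Br
Why: The silyl ketene acetal is brominated electrophilically; the C4 configuration is irrelevant because C4 becomes a planar enolate in step 11.

**Step 10**
Reactants: 12
Product: 13 aldehyde (C3–CHO; α-bromo ester and OTBS intact)
Conditions: PPTS, acetone/H2O 4:1, 55 °C
Reagents that add atoms: water, O (becomes the aldehyde oxygen)
Why: Acid-catalysed acetal hydrolysis unmasks the future C3 carbon; the hindered secondary TBS ether and the α-bromo ester tolerate these mild conditions.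

**Step 11**
Reactants: 13
Product: 14 trans-fused β-hydroxy ester, methyl 3-hydroxy-hydrindane-4-carboxylate (C3, C4 epimer mixture; C6-OTBS)
Conditions: SmI2 (2.5 equiv), THF, –78 °C → rt
Reagents that add atoms: none
Why: Intramolecular Sm-Reformatsky (aldol-type) closes the six-membered ring through the C3–C4 bond. The trans-ring fusion follows from the trans side chains, and the C3/C4 configuration is erased in steps 12–13.

**Step 12**
Reactants: 14
Product: 15 β-keto ester (C3 ketone, C4–H)
Conditions: Dess–Martin periodinane, NaHCO3, CH2Cl2, rt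
Reagents that add atoms: none
Why: Oxidation of the secondary alcohol gives an epimerisable β-keto ester, which is the substrate for the stereocontrolled C4 methylation.

**Step 13**
Reactants: 15
Product: 16 C4-methylated keto ester (C4 quaternary: Me axial, CO2Me equatorial)
Conditions: K2CO3, MeI, acetone, 50 °C
Reagents that add atoms: iodomethane, CI
Why: Enolate C-alkylation in the rigid trans-hydrindanone chair occurs along the axial trajectory anti to the axial C5–H (trans-diaxial), setting C4 with the Me cis to the future C3 methyl.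

**Step 14**
Reactants: 16
Product: 17 C3 enol triflate (C3(OTf)=C2)
Conditions: KHMDS, THF, –78 °C; then PhNTf2, –78 °C → 0 °C
Reagents that add atoms: N-phenylbis(trifluoromethanesulfonimide), O=S(=O)(C(F)(F)F)N(c1ccccc1)S(=O)(=O)C(F)(F)F
Why: Kinetic enolisation can only occur toward C2, since C4 is quaternary, so the triflate regiochemistry is fixed.

**Step 15**
Reactants: 17
Product: 18 C3-methyl alkene (C2=C3(Me))
Conditions: Pd(PPh3)4 (10 mol %), Me2Zn (3 equiv), THF, 65 °C
Reagents that add atoms: dimethylzinc, C[Zn]C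
Why: Negishi-type Pd/Me coupling of a vinyl triflate retains the alkene position, and the hindered ester is tolerated.

**Step 16**
Reactants: 18
Product: 19 enone (C1=O, C2=C3(Me))
Conditions: CrO3, 3,5-dimethylpyrazole, CH2Cl2, –20 → 0 °C
Reagents that add atoms: chromium trioxide, O=[Cr](=O)=O (source of the C=O oxygen)
Why: Salmond allylic oxidation acts at the only allylic methylene (C1; C4 is quaternary), giving the β-methyl enone needed for step 17 while the ring is still free of other alkenes.

**Step 17**
Reactants: 19; 20 vinylmagnesium bromide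
Product: 21 C1 ketone bearing C3 vinyl (C3 quaternary)
Conditions: CuBr·SMe2 (1.5 equiv), 20 (4 equiv), HMPA, THF, –78 → –30 °C; then NH4Cl/NH3
Reagents that add atoms: none beyond reactant 20 (vinyl group)
Why: Cuprate conjugate addition is axial at C3, anti to the axial C4-Me (trans-diaxial). This sets C3 with vinyl (C10) cis to CO2Me and C3-Me cis to C4-Me.

**Step 18**
Reactants: 21
Product: 22 C1 enol triflate with C3 vinyl (C1(OTf)=C2)
Conditions: KHMDS, THF, –78 °C; then PhNTf2
Reagents that add atoms: N-phenylbis(trifluoromethanesulfonimide), O=S(=O)(C(F)(F)F)N(c1ccccc1)S(=O)(=O)C(F)(F)F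
Why: Kinetic deprotonation at CH2 (C2) rather than tertiary C9 gives the regiodefined triflate, which masks C1 so that the later vinyl cleavage leaves the ring alkene untouched.

**Step 19**
Reactants: 22
Product: 23 C10 aldehyde (C3–CHO)
Conditions: OsO4 (5 mol %), 2,6-lutidine, NaIO4, dioxane/H2O 3:1, rt
Reagents that add atoms: osmium tetroxide, O=[Os](=O)(=O)=O (cat.; carbonyl oxygen via the cleaved diol); sodium periodate, [Na+].[O-]I(=O)=O
Why: Lemieux–Johnson cleavage is selective for the monosubstituted vinyl group over the electron-poor enol-triflate alkene.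

**Step 20**
Reactants: 23; 24 2-(triphenylphosphoranylidene)propanal
Product: 25 (E)-enal (C10=C11(Me)–C12HO)
Conditions: toluene, 110 °C, 36 h
Reagents that add atoms: none beyond reactant 24
Why: Wittig olefination with a stabilised ylide is E-selective, placing C3 trans to C12 as in the target; it tolerates the enol triflate and ester.

**Step 21**
Reactants: 25; 26 diethyl benzylphosphonate
Product: 27 (E,E)-dienyl triflate
Conditions: NaH, 26, THF, 0 °C → rt
Reagents that add atoms: none beyond reactant 26 (PhCH= unit)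
Why: Horner–Wadsworth–Emmons olefination of the enal gives the (E)-styryl unit completing C12=C13–Ph.

**Step 22**
Reactants: 27
Product: 28 C1-methyl ring alkene (C1(Me)=C2), TBS ether
Conditions: Pd(PPh3)4 (10 mol %), Me2Zn (3 equiv), THF, 65 °C
Reagents that add atoms: dimethylzinc, C[Zn]C
Why: Pd/Me coupling of the vinyl triflate (Negishi-type) installs the C1 methyl with retention; the diene and ester are untouched.

**Step 23**
Reactants: 28
Product: 29 C6 alcohol (C6 epimer mixture)
Conditions: TBAF, AcOH (1:1), THF, 40 °C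
Reagents that add atoms: none
Why: Buffered fluoride removes the TBS group; no enol triflate is present at this stage, so it is safe.

**Step 24**
Reactants: 29
Product: 30 C6 ketone
Conditions: Dess–Martin periodinane, NaHCO3, CH2Cl2, rt
Reagents that add atoms: none
Why: Oxidation converges the C6 epimers and regenerates the cyclopentanone needed for the second alkene.

**Step 25**
Reactants: 30
Product: 31 C6 enol triflate (C6(OTf)=C7)
Conditions: KHMDS, THF, –78 °C; then PhNTf2
Reagents that add atoms: N-phenylbis(trifluoromethanesulfonimide), O=S(=O)(C(F)(F)F)N(c1ccccc1)S(=O)(=O)C(F)(F)F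
Why: Kinetic enolisation occurs at CH2 (C7), not at the tertiary C5 beside the quaternary C4, so the C5 stereocentre is not touched.

**Step 26**
Reactants: 31
Product: 32 methyl ester of the target
Conditions: Pd(PPh3)4 (10 mol %), Me2Zn (3 equiv), THF, 65 °C
Reagents that add atoms: dimethylzinc, C[Zn]C
Why: Pd/Me coupling installs the C6 methyl on the trisubstituted cyclopentene.

**Step 27**
Reactants: 32
Product: 33 27-nor-zyggomphic acid B (target)
Conditions: LiSPr (from PrSH and n-BuLi), HMPA, THF, 25 → 50 °C; then 1 M HCl work-up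
Reagents that add atoms: none (PrS⁻ leaves as MeSPr; the acid hydrogen comes from the work-up)
Why: SN2 demethylation of the methyl ester occurs at the unhindered methyl carbon, so it is insensitive to the congested, doubly neopentylic acyl carbon. The diene, both ring alkenes and all five stereocentres are untouched.

---

**Compound list**

1 | cis-3,5-diacetoxycyclopent-1-ene (meso) | CC(=O)O[C@H]1C[C@@H](OC(C)=O)C=C1 | starting material
2 | (1R,4S)-4-hydroxycyclopent-2-en-1-yl acetate | O[C@@H]1C=C[C@H](OC(C)=O)C1 | intermediate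
3 | (R)-4-acetoxycyclopent-2-en-1-one | O=C1C=C[C@H](OC(C)=O)C1 | intermediate
4 | (R)-4-methylcyclopent-2-en-1-one | O=C1C=C[C@H](C)C1 | intermediate
5 | 2-(1,3-dioxolan-2-yl)ethylmagnesium bromide | Br[Mg]CCC1OCCO1 | starting material
6 | silyl enol ether (3S,4R)-3-[2-(1,3-dioxolan-2-yl)ethyl]-4-methylcyclopent-1-en-1-yl OTMS | C[C@@H]1CC(O[Si](C)(C)C)=C[C@H]1CCC2OCCO2 | intermediate
7 | allyl bromide | C=CCBr | starting material
8 | (2R,3S,4R)-2-allyl-3-[2-(1,3-dioxolan-2-yl)ethyl]-4-methylcyclopentan-1-one | O=C1C[C@@H](C)[C@H](CCC2OCCO2)[C@H]1CC=C | intermediate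
9 | C6-alcohol of 8 (C6 epimer mixture) | OC1C[C@@H](C)[C@H](CCC2OCCO2)[C@H]1CC=C | intermediate
10 | TBS ether of 9 | CC(C)(C)[Si](C)(C)OC1C[C@@H](C)[C@H](CCC2OCCO2)[C@H]1CC=C | intermediate
11 | methyl cyclopentylacetate, C6-OTBS, core as 8 | CC(C)(C)[Si](C)(C)OC1C[C@@H](C)[C@H](CCC2OCCO2)[C@H]1CC(=O)OC | intermediate
12 | α-bromo ester (C4–Br, epimer mixture) | CC(C)(C)[Si](C)(C)OC1C[C@@H](C)[C@H](CCC2OCCO2)[C@H]1C(Br)C(=O)OC | intermediate
13 | aldehyde from acetal hydrolysis | CC(C)(C)[Si](C)(C)OC1C[C@@H](C)[C@H](CCC=O)[C@H]1C(Br)C(=O)OC | intermediate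
14 | trans-fused hydrindane β-hydroxy ester (C3-OH, C4-CO2Me; C3/C4/C6 unspecified) | C1CC(O)C(C(=O)OC)[C@H]2C(O[Si](C)(C)C(C)(C)C)C[C@@H](C)[C@H]12 | intermediate
15 | β-keto ester (C3=O, C4-H) | C1CC(=O)C(C(=O)OC)[C@H]2C(O[Si](C)(C)C(C)(C)C)C[C@@H](C)[C@H]12 | intermediate
16 | C4-methyl keto ester | C1CC(=O)[C@](C)(C(=O)OC)[C@H]2C(O[Si](C)(C)C(C)(C)C)C[C@@H](C)[C@H]12 | intermediate
17 | C3 enol triflate | C1C=C(OS(=O)(=O)C(F)(F)F)[C@](C)(C(=O)OC)[C@H]2C(O[Si](C)(C)C(C)(C)C)C[C@@H](C)[C@H]12 | intermediate
18 | C3-methyl alkene | C1C=C(C)[C@](C)(C(=O)OC)[C@H]2C(O[Si](C)(C)C(C)(C)C)C[C@@H](C)[C@H]12 | intermediate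
19 | enone (C1=O) | O=C1C=C(C)[C@](C)(C(=O)OC)[C@H]2C(O[Si](C)(C)C(C)(C)C)C[C@@H](C)[C@H]12 | intermediate
20 | vinylmagnesium bromide | C=C[Mg]Br | starting material
21 | C3-vinyl C1-ketone | O=C1C[C@](C)(C=C)[C@](C)(C(=O)OC)[C@H]2C(O[Si](C)(C)C(C)(C)C)C[C@@H](C)[C@H]12 | intermediate
22 | C1 enol triflate, C3-vinyl | FC(F)(F)S(=O)(=O)OC1=C[C@](C)(C=C)[C@](C)(C(=O)OC)[C@H]2C(O[Si](C)(C)C(C)(C)C)C[C@@H](C)[C@H]12 | intermediate
23 | C10 aldehyde | FC(F)(F)S(=O)(=O)OC1=C[C@](C)(C=O)[C@](C)(C(=O)OC)[C@H]2C(O[Si](C)(C)C(C)(C)C)C[C@@H](C)[C@H]12 | intermediate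
24 | 2-(triphenylphosphoranylidene)propanal | CC(C=O)=P(c1ccccc1)(c1ccccc1)c1ccccc1 | starting material
25 | (E)-enal | FC(F)(F)S(=O)(=O)OC1=C[C@](C)(/C=C(C)/C=O)[C@](C)(C(=O)OC)[C@H]2C(O[Si](C)(C)C(C)(C)C)C[C@@H](C)[C@H]12 | intermediate
26 | diethyl benzylphosphonate | CCOP(=O)(Cc1ccccc1)OCC | starting material
27 | (E,E)-diene triflate | FC(F)(F)S(=O)(=O)OC1=C[C@](C)(/C=C(C)/C=C/c2ccccc2)[C@](C)(C(=O)OC)[C@H]2C(O[Si](C)(C)C(C)(C)C)C[C@@H](C)[C@H]12 | intermediate
28 | C1-methyl diene, C6-OTBS | CC1=C[C@](C)(/C=C(C)/C=C/c2ccccc2)[C@](C)(C(=O)OC)[C@H]2C(O[Si](C)(C)C(C)(C)C)C[C@@H](C)[C@H]12 | intermediate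
29 | C6 alcohol | CC1=C[C@](C)(/C=C(C)/C=C/c2ccccc2)[C@](C)(C(=O)OC)[C@H]2C(O)C[C@@H](C)[C@H]12 | intermediate
30 | C6 ketone | CC1=C[C@](C)(/C=C(C)/C=C/c2ccccc2)[C@](C)(C(=O)OC)[C@H]2C(=O)C[C@@H](C)[C@H]12 | intermediate
31 | C6 enol triflate | CC1=C[C@](C)(/C=C(C)/C=C/c2ccccc2)[C@](C)(C(=O)OC)[C@H]2C(OS(=O)(=O)C(F)(F)F)=C[C@@H](C)[C@H]12 | intermediate
32 | methyl ester of target | CC1=C[C@](C)(/C=C(C)/C=C/c2ccccc2)[C@](C)(C(=O)OC)[C@H]2C(C)=C[C@@H](C)[C@H]12 | intermediate
33 | 27-nor-zyggomphic acid B | CC1=C[C@](C)(/C=C(C)/C=C/c2ccccc2)[C@](C)(C(=O)O)[C@H]2C(C)=C[C@@H](C)[C@H]12 | target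

---

**Total steps:** 27. **Longest linear sequence:** 27, from 1 (all other components are purchased building blocks).

**Three steps most likely to fail**
1. **Step 17 (vinyl conjugate addition to form the C3/C4 vicinal quaternary centres).**
 - Fallback: add MeMgBr/CeCl3 1,2 to enone 19 to give the tertiary allylic alcohol.
 - Then run an Eschenmoser–Claisen [3,3] shift, which delivers the C10 carbon to C3 suprafacially and forms C1(Me)=C2 directly.
 - Convert the C10–C11 amide to the methyl ketone with MeLi at –78 °C; the doubly neopentylic C4 ester is inert to it.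
 - Form the more-substituted enol triflate (Tf2O, 2,6-di-tert-butyl-4-methylpyridine) and couple it with (E)-styrylboronic acid (Suzuki) to build the C11–C12=C13–Ph diene. The C10=C11 geometry then has to be checked against the (E) requirement.
2. **Step 13 (facial selectivity of C4 methylation).**
 - Fallback: set C4 before ring closure. α-Methylate ester 11, brominate to the tertiary α-bromo ester, then close with the SmI2 Reformatsky so that C3/C4 are set by the cyclisation transition state.
 - Carry on with the same downstream sequence.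
3. **Step 20 (Wittig on the neopentylic aldehyde flanked by two quaternary carbons).**
 - Fallback: switch to a Masamune–Roush HWE with triethyl 2-phosphonopropionate.
 - Then DIBAL reduction and Dess–Martin oxidation to enal 25.
 - If that also fails, use the Claisen-derived methyl ketone / enol-triflate / Suzuki route from fallback 1.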